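**Retrosynthetic overview**

1. The strategy rests on C8, the CH–CH3 carbon of the eight-membered ring. It lies between C7 (benzylic C–O carbon on ring B) and C8' (which carries C9' and the C7'H2 link to ring A); with C7 as ketone and C9' as ester, taking C8 out leaves a dibenzo-fused seven-membered β-keto ester.
2. Target 20 ⇐ benzyl ether 19 ⇐ lactol 18 ⇐ bridged γ-lactone 17 (the tetrahydrofuran C7–O–C9'–C8'–C8 at the lactone level) ⇐ hydroxy ester 16 ⇐ eight-membered γ-keto ester 15.
3. 15 ⇐ seven-membered β-keto ester 12 + 1,1-diiodoethane 13: CH(CH3) is inserted between C7 and C8' through a cyclopropanolate whose C7–C8' bond is temporary.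
4. 12 ⇐ Dieckmann closure of biaryl diester 11 ⇐ atroposelective opening of biaryl lactone 7 (axis set here and carried into 15, where it governs C7, C8 and C8') ⇐ ester-tethered Pd arylation of 6 (from phenol 4 and acid 5).
5. Ring order: biaryl pyranone (temporary tether) → seven-membered carbocycle → eight-membered carbocycle → bridging lactone/tetrahydrofuran.

Key step: step 8

Assumption: the target SMILES defines no biaryl axis; by hand modelling of the bridged core, the 7,9'-oxygen bridge of the (7R,8R,8'R) compound fits without severe strain only the aR (M) twist (torsion C3–C2–C2'–C3' negative), so that atropisomer is taken as the target. SMILES strings cannot show the axis, so it is given in the names.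

Numbering in names: ring B = C1–C6 (C7 on C1, biaryl bond at C2, OMe at C3, C4, C5); ring A = C1'–C6' (C7' on C1', biaryl bond at C2', O at C3', OMe at C4', C5'); C8 bears CH3; C8' bears C9'.

**Route**

Step 1
Reactants: 1 3-hydroxy-4,5-dimethoxybenzaldehyde; 2 trimethyl phosphonoacetate
Product: 3 methyl (E)-3-(3-hydroxy-4,5-dimethoxyphenyl)prop-2-enoate
Conditions: NaH (2.2 equiv), THF, 0 °C → rt; 1 M HCl
Reagents that add atoms: trimethyl phosphonoacetate, COC(=O)CP(=O)(OC)OC
Why: Horner–Wadsworth–Emmons olefination, in which the second equivalent of base covers the phenol and the stabilized phosphonate anion should give the E-cinnamate (the alkene geometry is removed in step 2).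

Step 2
Reactants: 3 methyl (E)-3-(3-hydroxy-4,5-dimethoxyphenyl)prop-2-enoate
Product: 4 methyl 3-(3-hydroxy-4,5-dimethoxyphenyl)propanoate
Conditions: H2 (1 atm), 10% Pd/C, MeOH, rt
Reagents that add atoms: none
Why: Catalytic hydrogenation of the conjugated alkene, which leaves the arene, the ester and the free phenol untouched.

Step 3
Reactants: 4 methyl 3-(3-hydroxy-4,5-dimethoxyphenyl)propanoate; 5 2-bromo-3,4,5-trimethoxybenzoic acid
Product: 6 2,3-dimethoxy-5-(3-methoxy-3-oxopropyl)phenyl 2-bromo-3,4,5-trimethoxybenzoate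
Conditions: EDC·HCl, DMAP (cat.), CH2Cl2, 0 °C → rt
Reagents that add atoms: none
Why: Steglich esterification of the ring A phenol with the ring B acid, which installs the ester tether that later fixes where the biaryl bond forms.

Step 4
Reactants: 6 2,3-dimethoxy-5-(3-methoxy-3-oxopropyl)phenyl 2-bromo-3,4,5-trimethoxybenzoate
Product: 7 methyl 3-(3,4,8,9,10-pentamethoxy-6-oxo-6H-benzo[c]chromen-1-yl)propanoate (six-membered biaryl lactone, helically labile)
Conditions: Pd(OAc)2 (10 mol%), PPh3 (20 mol%), NaOAc, DMA, 130 °C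
Reagents that add atoms: none
Why: Palladium-catalysed intramolecular direct arylation (zerovalent palladium inserts into C–Br, acetate-assisted C–H palladation, reductive elimination); only C2' of ring A can give the six-membered lactone because the other position ortho to the ester oxygen (C4') carries OMe, so the C2–C2' bond is formed with forced regiochemistry.

Step 5
Reactants: 7 methyl 3-(3,4,8,9,10-pentamethoxy-6-oxo-6H-benzo[c]chromen-1-yl)propanoate; 8 benzyl alcohol
Product: 9 benzyl (aR)-2-[2-hydroxy-3,4-dimethoxy-6-(3-methoxy-3-oxopropyl)phenyl]-3,4,5-trimethoxybenzoate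
Conditions: 3,5-bis(trifluoromethyl)phenyl thiourea of either 9-amino-9-deoxy-epi-quinidine or 9-amino-9-deoxy-epi-quinine (10 mol%; pseudoenantiomer chosen for the axial configuration of 9), BnOH (3 equiv), PhCF3, 4 Å MS, rt
Reagents that add atoms: benzyl alcohol, OCc1ccccc1
Why: Atroposelective transesterification of a configurationally labile biaryl lactone (dynamic kinetic resolution): the helical forms of 7 interconvert fast, the thiourea binds the lactone carbonyl while the quinuclidine delivers benzyl alcohol to one of them, and ring opening freezes the tetra-ortho-substituted axis, intended as aR (the sense is to be assigned on 9, which settles the choice of catalyst).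

Step 6
Reactants: 9 benzyl (aR)-2-[2-hydroxy-3,4-dimethoxy-6-(3-methoxy-3-oxopropyl)phenyl]-3,4,5-trimethoxybenzoate; 10 benzyl bromide
Product: 11 benzyl (aR)-2-[2-(benzyloxy)-3,4-dimethoxy-6-(3-methoxy-3-oxopropyl)phenyl]-3,4,5-trimethoxybenzoate
Conditions: BnBr, K2CO3, DMF, 0 °C → rt
Reagents that add atoms: benzyl bromide, BrCc1ccccc1
Why: Williamson etherification of the phenoxide, fast enough at low temperature to outrun re-closure to the labile lactone, so the aR axis of the open biaryl should be kept.

Step 7
Reactants: 11 benzyl (aR)-2-[2-(benzyloxy)-3,4-dimethoxy-6-(3-methoxy-3-oxopropyl)phenyl]-3,4,5-trimethoxybenzoate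
Product: 12 methyl (aR)-11-(benzyloxy)-1,2,3,9,10-pentamethoxy-5-oxo-6,7-dihydro-5H-dibenzo[a,c][7]annulene-6-carboxylate (seven-membered β-keto ester: C7 ketone, C8' methyl ester, C8' labile)
Conditions: LiN(SiMe3)2 (2.2 equiv), THF (0.01 M), −78 → −20 °C; AcOH, −40 °C; cold work-up, used at once
Reagents that add atoms: none
Why: Dieckmann condensation in which the lithium enolate at C8' attacks the ring B benzyl ester in a 7-exo-trig closure driven by loss of benzyloxide and deprotonation of the product; closure needs no passage through a coplanar biaryl, so the twist sense is retained, and the cold quench and immediate use guard the axis of the seven-membered ring.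

Step 8
Reactants: 12 methyl (aR)-11-(benzyloxy)-1,2,3,9,10-pentamethoxy-5-oxo-6,7-dihydro-5H-dibenzo[a,c][7]annulene-6-carboxylate; 13 1,1-diiodoethane
Product: 15 methyl (aR,8R,8'R)-12-(benzyloxy)-1,2,3,10,11-pentamethoxy-6-methyl-5-oxo-5,6,7,8-tetrahydrodibenzo[a,c][8]annulene-7-carboxylate (eight-membered γ-keto ester: C7 ketone; C8 methyl; C8' methyl ester), via iodozinc cyclopropanolate 14 (not isolated)
Conditions: Et2Zn (5 equiv), CH3CHI2 (5 equiv), CH2Cl2, 0 °C; sat. aq NH4Cl
Reagents that add atoms: 1,1-diiodoethane, CC(I)I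
Why: Et2Zn deprotonates 12 to its zinc enolate, which is C-alkylated at C8' by the ethylidene carbenoid EtZnCH(CH3)I; the zinc homoenolate so formed adds to the C7 aryl ketone in a 3-exo-trig closure to the donor–acceptor cyclopropanolate 14, whose C7–C8' bond (pushed by the alkoxide, pulled by the ester) then breaks to leave the zinc ester enolate of the eight-membered ring, protonated on work-up. This is the zinc-carbenoid chain extension of β-keto esters to γ-keto esters, known with the carbenoid from 1,1-diiodoethane and with α-substituted and cyclic substrates, applied here to a biaryl-bridged ring. The cyclopropane is the only ring closed directly; the eight-membered ring arises by expansion of the seven-membered one, which avoids an end-to-end medium-ring closure. C8 is set by the face on which the homoenolate carbon meets the C7 carbonyl beneath the twisted aR biaryl and C8' by protonation of the ester enolate; both are enolizable, so they should end, or be brought in steps 9 and 10, in the arrangement dictated by the axis (methyl and ester cis, methyl on the outer side of the ring), and epimers are carried on unseparated. The step needs C-alkylation at C8' and closure onto the ketone, not the ester, which the more electrophilic aryl ketone and the 3-exo geometry should secure, and no second insertion, which the unreactive product zinc ester enolate should secure. The biaryl twist only widens during the expansion and the mixture stays at 0 °C, so the aR axis should pass into 15 unchanged.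

Step 9
Reactants: 15 methyl (aR,8R,8'R)-12-(benzyloxy)-1,2,3,10,11-pentamethoxy-6-methyl-5-oxo-5,6,7,8-tetrahydrodibenzo[a,c][8]annulene-7-carboxylate
Product: 16 methyl (aR,7R,8R,8'R)-12-(benzyloxy)-5-hydroxy-1,2,3,10,11-pentamethoxy-6-methyl-5,6,7,8-tetrahydrodibenzo[a,c][8]annulene-7-carboxylate (C7 alcohol)
Conditions: RuCl(p-cymene)[(R,R)-TsDPEN] (5 mol%), HCO2H/Et3N (5:2), DMF, 40 °C
Reagents that add atoms: none
Why: Noyori–Ikariya asymmetric transfer hydrogenation with dynamic kinetic resolution: the (R,R) catalyst delivers hydride in the sense that gives (R)-1-arylalkanols, hence 7R, which should also be the carbonyl face turned away from ring A in the aR ketone, while C8 epimerizes through the enol in the amine/formic acid medium and the epimer with methyl anti to the incoming hydride is reduced faster (cis 7-OH/8-CH3, 8R); any aS ketone from axis erosion is mismatched and gives an alcohol that cannot close in step 10, so enantiopurity is upgraded.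

Step 10
Reactants: 16 methyl (aR,7R,8R,8'R)-12-(benzyloxy)-5-hydroxy-1,2,3,10,11-pentamethoxy-6-methyl-5,6,7,8-tetrahydrodibenzo[a,c][8]annulene-7-carboxylate
Product: 17 (aR,7R,8R,8'R)-3'-benzyloxy-3,4,5,4',5'-pentamethoxy-8-methyl-dibenzocyclooctadiene 9',7-lactone (γ-lactone C7–O–C9'(=O)–C8' bridging the eight-membered ring)
Conditions: t-BuOK (0.3 equiv), THF, 0 °C → rt; AcOH
Reagents that add atoms: none
Why: Base-catalysed lactonization (intramolecular transesterification, 5-exo-trig): only the 8'R epimer, with the ester cis to the C7 alkoxide across C8, can bridge, and reversible ester enolization under t-BuOK feeds any 8'S epimer into it, so C8' is fixed here by C7.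

Step 11
Reactants: 17 (aR,7R,8R,8'R)-3'-benzyloxy-3,4,5,4',5'-pentamethoxy-8-methyl-dibenzocyclooctadiene 9',7-lactone
Product: 18 the corresponding lactol (C9' hemiacetal, anomers)
Conditions: i-Bu2AlH (1.2 equiv), CH2Cl2, −78 °C; Rochelle salt
Reagents that add atoms: none
Why: Partial reduction of a γ-lactone by i-Bu2AlH, which stops at the aluminium hemiacetal at −78 °C; the new C9' centre is removed in step 12.

Step 12
Reactants: 18 lactol
Product: 19 (aR,7R,8R,8'R)-3'-benzyloxy-7,9'-epoxy-3,4,5,4',5'-pentamethoxy-8-methyl-dibenzocyclooctadiene (benzyl ether of the target)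
Conditions: Et3SiH, BF3·OEt2, CH2Cl2, −78 → −40 °C
Reagents that add atoms: none
Why: Ionic hydrogenation of the lactol: BF3 ionizes the anomeric hydroxyl to the oxocarbenium ion at C9', which Et3SiH reduces to the CH2 of the tetrahydrofuran without touching a stereocentre, the low temperature sparing the benzylic C7–O bond and the benzyl ether.

Step 13
Reactants: 19 benzyl ether of the target
Product: 20 CNP0322364.1, (aR,7R,8R,8'R)-7,9'-epoxy-3,4,5,4',5'-pentamethoxy-8-methyl-dibenzocyclooctadien-3'-ol
Conditions: H2 (1 atm), 10% Pd/C, EtOAc, rt, stopped at full conversion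
Reagents that add atoms: none
Why: Hydrogenolysis of the aryl benzyl ether, which is cleaved much faster than the hindered cyclic benzylic C7–O bond under neutral conditions, frees the ring A phenol.

**Compound list**

1 | 3-hydroxy-4,5-dimethoxybenzaldehyde | COc1cc(C=O)cc(O)c1OC | starting material
2 | trimethyl phosphonoacetate | COC(=O)CP(=O)(OC)OC | starting material
3 | methyl (E)-3-(3-hydroxy-4,5-dimethoxyphenyl)prop-2-enoate | COC(=O)/C=C/c1cc(O)c(OC)c(OC)c1 | intermediate
4 | methyl 3-(3-hydroxy-4,5-dimethoxyphenyl)propanoate | COC(=O)CCc1cc(O)c(OC)c(OC)c1 | intermediate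
5 | 2-bromo-3,4,5-trimethoxybenzoic acid | COc1cc(C(=O)O)c(Br)c(OC)c1OC | starting material
6 | 2,3-dimethoxy-5-(3-methoxy-3-oxopropyl)phenyl 2-bromo-3,4,5-trimethoxybenzoate | COC(=O)CCc1cc(OC)c(OC)c(OC(=O)c2cc(OC)c(OC)c(OC)c2Br)c1 | intermediate
7 | methyl 3-(3,4,8,9,10-pentamethoxy-6-oxo-6H-benzo[c]chromen-1-yl)propanoate | COC(=O)CCc1cc(OC)c(OC)c2OC(=O)c3cc(OC)c(OC)c(OC)c3-c12 | intermediate
8 | benzyl alcohol | OCc1ccccc1 | starting material
9 | benzyl (aR)-2-[2-hydroxy-3,4-dimethoxy-6-(3-methoxy-3-oxopropyl)phenyl]-3,4,5-trimethoxybenzoate | COC(=O)CCc1cc(OC)c(OC)c(O)c1-c1c(OC)c(OC)c(OC)cc1C(=O)OCc1ccccc1 | intermediate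
10 | benzyl bromide | BrCc1ccccc1 | starting material
11 | benzyl (aR)-2-[2-(benzyloxy)-3,4-dimethoxy-6-(3-methoxy-3-oxopropyl)phenyl]-3,4,5-trimethoxybenzoate | COC(=O)CCc1cc(OC)c(OC)c(OCc2ccccc2)c1-c1c(OC)c(OC)c(OC)cc1C(=O)OCc1ccccc1 | intermediate
12 | methyl (aR)-11-(benzyloxy)-1,2,3,9,10-pentamethoxy-5-oxo-6,7-dihydro-5H-dibenzo[a,c][7]annulene-6-carboxylate (seven-membered β-keto ester, C8' labile) | COc1cc2c(c(OCc3ccccc3)c1OC)-c1c(cc(OC)c(OC)c1OC)C(=O)C(C2)C(=O)OC | intermediate
13 | 1,1-diiodoethane | CC(I)I | starting material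
14 | iodozinc cyclopropanolate (cyclopropane C7–C8–C8' fused to the seven-membered ring; zinc alkoxide on C7, methyl on C8, ester on C8') | COc1cc2c(c(OCc3ccccc3)c1OC)-c1c(cc(OC)c(OC)c1OC)C1(O[Zn]I)C(C)C1(C2)C(=O)OC | intermediate
15 | methyl (aR,8R,8'R)-12-(benzyloxy)-1,2,3,10,11-pentamethoxy-6-methyl-5-oxo-5,6,7,8-tetrahydrodibenzo[a,c][8]annulene-7-carboxylate (eight-membered γ-keto ester) | COc1cc2c(c(OCc3ccccc3)c1OC)-c1c(cc(OC)c(OC)c1OC)C(=O)[C@H](C)[C@@H](C2)C(=O)OC | intermediate
16 | methyl (aR,7R,8R,8'R)-12-(benzyloxy)-5-hydroxy-1,2,3,10,11-pentamethoxy-6-methyl-5,6,7,8-tetrahydrodibenzo[a,c][8]annulene-7-carboxylate | COc1cc2c(c(OCc3ccccc3)c1OC)-c1c(cc(OC)c(OC)c1OC)[C@H](O)[C@H](C)[C@@H](C2)C(=O)OC | intermediate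
17 | (aR,7R,8R,8'R)-3'-benzyloxy-3,4,5,4',5'-pentamethoxy-8-methyl-dibenzocyclooctadiene 9',7-lactone | COc1cc2c(c(OCc3ccccc3)c1OC)-c1c(cc(OC)c(OC)c1OC)[C@@H]1OC(=O)[C@H](C2)[C@H]1C | intermediate
18 | lactol of 17 (C9' hemiacetal, anomers) | COc1cc2c(c(OCc3ccccc3)c1OC)-c1c(cc(OC)c(OC)c1OC)[C@@H]1OC(O)[C@H](C2)[C@H]1C | intermediate
19 | (aR,7R,8R,8'R)-3'-benzyloxy-7,9'-epoxy-3,4,5,4',5'-pentamethoxy-8-methyl-dibenzocyclooctadiene | COc1cc2c(c(OCc3ccccc3)c1OC)-c1c(cc(OC)c(OC)c1OC)[C@@H]1OC[C@H](C2)[C@H]1C | intermediate
20 | CNP0322364.1, (aR,7R,8R,8'R)-7,9'-epoxy-3,4,5,4',5'-pentamethoxy-8-methyl-dibenzocyclooctadien-3'-ol | COc1cc2c(c(O)c1OC)-c1c(cc(OC)c(OC)c1OC)[C@@H]1OC[C@H](C2)[C@H]1C | target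

**Count**

Total steps: 13. Longest linear sequence: 13 steps (1 → 20; acid 5 joins at step 3).

**Steps most likely to fail**

Step 8. The fully substituted zinc enolate may be alkylated too slowly by the secondary carbenoid, so that 12 is recovered or O-alkylated, or loses axial purity while it waits. The fallback is a Dowd–Beckwith radical ring expansion followed by a separate methylation, setting out from 12 and returning at 15. The sodium enolate of 12 (NaH, THF/DMPU) is alkylated at C8' with CH2Br2 to the bromomethyl β-keto ester F1. Bu3SnH with Et3B/air in toluene at 0 °C → rt then generates the primary radical, which adds 3-exo to the C7 carbonyl; the cyclopropyloxy radical fragments at C7–C8' to the ester-stabilized C8' radical and gives the eight-membered γ-keto ester lacking the methyl group F2. Kinetic enolization at C8, α to the aryl ketone (LiN(SiMe3)2, THF, −78 °C), and MeI then give 15; its C8 and C8' epimers converge in steps 9 and 10.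

Step 9. The hindered medium-ring ketone may not turn over, C8 may enolize too slowly, or hydride may reach the wrong face of C7. The fallback uses substrate-controlled reduction and, if needed, inversion at C7, setting out from 15 and returning at 17. 15 is equilibrated at C8 (DBU, toluene) and reduced with NaBH4 (MeOH/THF, 0 °C). A 7R alcohol is 16 and goes on through step 10. A 7S alcohol, the (aR,7S,8R,8'R)-hydroxy ester F3, is saponified (LiOH, THF/H2O) to the (aR,7S,8R,8'R)-hydroxy acid F4 and closed by Mitsunobu lactonization (PPh3, DIAD, THF, 0 °C), the carboxylate displacing the activated benzylic oxygen with inversion, to reach 17.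

Step 5. Atroposelectivity may be low on this lactone, or the open ester may re-close to the labile lactone and erode it. The fallback replaces catalyst control by a stoichiometric chiral alkoxide and a separation, setting out from 7 and returning at 12. Sodium menthoxide (whichever enantiomer favours aR) in THF at −20 °C opens 7 to the menthyl (aR)-hydroxy biaryl ester F5, whose two atropo-diastereomers are separable by chromatography or crystallization. Benzylation (BnBr, K2CO3, DMF) gives the menthyl (aR)-benzyloxy biaryl ester F6, and Dieckmann closure (LiN(SiMe3)2 or KOt-Bu, THF) with loss of menthol returns to 12.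

**Further compounds**

F1 | step 8 | methyl (aR)-11-(benzyloxy)-6-(bromomethyl)-1,2,3,9,10-pentamethoxy-5-oxo-6,7-dihydro-5H-dibenzo[a,c][7]annulene-6-carboxylate | COc1cc2c(c(OCc3ccccc3)c1OC)-c1c(cc(OC)c(OC)c1OC)C(=O)C(CBr)(C2)C(=O)OC
F2 | step 8 | methyl (aR)-12-(benzyloxy)-1,2,3,10,11-pentamethoxy-5-oxo-5,6,7,8-tetrahydrodibenzo[a,c][8]annulene-7-carboxylate (C8' epimers) | COc1cc2c(c(OCc3ccccc3)c1OC)-c1c(cc(OC)c(OC)c1OC)C(=O)CC(C2)C(=O)OC
F3 | step 9 | methyl (aR,7S,8R,8'R)-12-(benzyloxy)-5-hydroxy-1,2,3,10,11-pentamethoxy-6-methyl-5,6,7,8-tetrahydrodibenzo[a,c][8]annulene-7-carboxylate | COc1cc2c(c(OCc3ccccc3)c1OC)-c1c(cc(OC)c(OC)c1OC)[C@@H](O)[C@H](C)[C@@H](C2)C(=O)OC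
F4 | step 9 | (aR,7S,8R,8'R)-12-(benzyloxy)-5-hydroxy-1,2,3,10,11-pentamethoxy-6-methyl-5,6,7,8-tetrahydrodibenzo[a,c][8]annulene-7-carboxylic acid | COc1cc2c(c(OCc3ccccc3)c1OC)-c1c(cc(OC)c(OC)c1OC)[C@@H](O)[C@H](C)[C@@H](C2)C(=O)O
F5 | step 5 | menthyl (aR)-2-[2-hydroxy-3,4-dimethoxy-6-(3-methoxy-3-oxopropyl)phenyl]-3,4,5-trimethoxybenzoate (the structures of F5 and F6 do not show the hand of the menthyl group) | CC(C)C1CCC(C)CC1OC(=O)c1cc(OC)c(OC)c(OC)c1-c1c(O)c(OC)c(OC)cc1CCC(=O)OC
F6 | step 5 | menthyl (aR)-2-[2-(benzyloxy)-3,4-dimethoxy-6-(3-methoxy-3-oxopropyl)phenyl]-3,4,5-trimethoxybenzoate | CC(C)C1CCC(C)CC1OC(=O)c1cc(OC)c(OC)c(OC)c1-c1c(OCc2ccccc2)c(OC)c(OC)cc1CCC(=O)OC
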